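The middle flavan unit is disconnected at C3–C4 and O1–C2. Its C4 bears the C8 ring of the catechin unit and stands ortho to the ring-A oxygen O1, so ring A with C4 can be traced back to an ortho-quinone methide, while C2–C3 is a glycolaldehyde fragment. A single aminocatalytic operation joins the enamine of silyloxyacetaldehyde to that quinone methide and closes pyran ring C as a lactol, setting C3 and C4. The precursor is an ortho-hydroxybenzhydrol made from 8-formyl penta-O-benzylcatechin and a phloroglucinol-type phenol that already carries the benzylated epicatechin gallate unit para to its hydroxyl (the later 4→6 bond). C2 arylation, galloylation and hydrogenolysis complete the target.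

Key step: step 12

Assumption: the enamine of 19 reacts on the face remote from the catalyst's diaryl(silyloxy)methyl group with the catechin ring anti to the enamine C=C, as alkyl-aldehyde enamines do with nitroalkenes; on that model the (S)-catalyst gives the required C4 configuration.

Step 1
Reactants: 1 (−)-epicatechin
Product: 2 5,7,3',4'-tetra-O-benzyl-(−)-epicatechin
Conditions: BnBr, K2CO3, DMF, 0 °C → rt
Reagents that add atoms: benzyl bromide, BrCc1ccccc1
Why: Williamson ether synthesis: carbonate ionises the four phenols but not the secondary C3 alcohol, so only the phenols are benzylated and C2 and C3 keep their configuration.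

Step 2
Reactants: 2 5,7,3',4'-tetra-O-benzyl-(−)-epicatechin; 3 3,4,5-tris(benzyloxy)benzoic acid
Product: 4 hepta-O-benzyl-(−)-epicatechin gallate (5,7,3',4'-tetra-O-benzylepicatechin 3-O-tri-O-benzylgallate)
Conditions: 3 (1.5 equiv), DCC, DMAP, CH2Cl2, rt
Reagents that add atoms: none
Why: Steglich esterification: the carbodiimide-activated acid is passed on by DMAP as the N-acylpyridinium ion to the axial C3 hydroxyl, the only free hydroxyl, and C3 is retained because only its O–H bond reacts.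

Step 3
Reactants: 4 hepta-O-benzyl-(−)-epicatechin gallate
Product: 5 4β-(2-ethoxyethoxy)-hepta-O-benzylepicatechin gallate (C4 ether trans to the C3 ester)
Conditions: DDQ, 2-ethoxyethanol, CH2Cl2, rt
Reagents that add atoms: 2-ethoxyethanol, CCOCCO
Why: DDQ benzylic oxidation: hydride is taken from C4, the benzylic position activated by the A-ring oxygens, and the cation is captured by the alcohol on the β face, anti to the C2 aryl and the C3 acyloxy group, which sets C4 trans to O3.

Step 4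
Reactants: 6 3,5-bis(benzyloxy)phenol
Product: 7 [3,5-bis(benzyloxy)phenoxy]triisopropylsilane
Conditions: TIPSCl, imidazole, DMF, rt
Reagents that add atoms: triisopropylsilyl chloride, CC(C)[Si](Cl)(C(C)C)C(C)C
Why: Silyl ether formation at the only hydroxyl; the triisopropylsilyl group is chosen because it later shields both carbons ortho to this oxygen.

Step 5
Reactants: 5 4β-(2-ethoxyethoxy)-hepta-O-benzylepicatechin gallate; 7 [3,5-bis(benzyloxy)phenoxy]triisopropylsilane
Product: 8 4β-[2,6-bis(benzyloxy)-4-(triisopropylsilyloxy)phenyl]-hepta-O-benzylepicatechin gallate (3,4-trans)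
Conditions: 7 (3 equiv), TMSOTf (0.2 equiv), CH2Cl2, −78 → −40 °C; Et3N
Reagents that add atoms: none
Why: Friedel–Crafts alkylation by a flavan-4-yl cation, the reaction type of Lewis-acid procyanidin couplings: TMSOTf ionises the C4 ether, the excess arene intercepts the cation before the A ring of a second molecule can, it bonds through its carbon para to the silyloxy group because the two ortho carbons lie under the triisopropylsilyl group, and attack anti to the C2 aryl and the C3 gallate (which can bridge the α face) sets C4 as 3,4-trans.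

Step 6
Reactants: 8 4β-[2,6-bis(benzyloxy)-4-(triisopropylsilyloxy)phenyl]-hepta-O-benzylepicatechin gallate
Product: 9 4β-[2,6-bis(benzyloxy)-4-hydroxyphenyl]-hepta-O-benzylepicatechin gallate
Conditions: TBAF, AcOH, THF, 0 °C
Reagents that add atoms: none
Why: Fluoride desilylation: the aryl silyl ether is cleaved fast at 0 °C and the acetic acid buffer keeps the gallate ester and the benzyl ethers intact.

Step 7
Reactants: 10 (+)-catechin
Product: 11 5,7,3',4'-tetra-O-benzyl-(+)-catechin
Conditions: BnBr, K2CO3, DMF, rt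
Reagents that add atoms: benzyl bromide, BrCc1ccccc1
Why: Williamson ether synthesis: carbonate ionises the four phenols but not the secondary alcohol, so only the phenols are benzylated and C2 and C3 keep their configuration.

Step 8
Reactants: 11 5,7,3',4'-tetra-O-benzyl-(+)-catechin
Product: 12 3,5,7,3',4'-penta-O-benzyl-(+)-catechin
Conditions: NaH, BnBr, DMF, 0 °C → rt
Reagents that add atoms: benzyl bromide, BrCc1ccccc1
Why: Williamson ether synthesis on the sodium alkoxide of the remaining secondary alcohol, with retention at C3 because only the O–H bond is involved.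

Step 9
Reactants: 12 3,5,7,3',4'-penta-O-benzyl-(+)-catechin
Product: 13 8-bromo-penta-O-benzylcatechin
Conditions: NBS (1.0 equiv), CH2Cl2, −40 → 0 °C
Reagents that add atoms: N-bromosuccinimide, O=C1CCC(=O)N1Br
Why: Electrophilic aromatic bromination: C8, flanked by O1 and the C7 ether, is the more accessible activated A-ring carbon, whereas C6 sits between two benzyloxy groups, so one equivalent of NBS at low temperature should brominate C8.

Step 10
Reactants: 13 8-bromo-penta-O-benzylcatechin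
Product: 16 8-formyl-penta-O-benzylcatechin, via 8-lithio species 14 (not isolated), via lithium hemiaminal alkoxide 15 (not isolated)
Conditions: n-BuLi, THF, −78 °C; DMF, −78 → 0 °C; H2O
Reagents that add atoms: N,N-dimethylformamide, CN(C)C=O
Why: Bromine–lithium exchange is faster at −78 °C than deprotonation of the benzylic ethers, and the aryllithium adds once to DMF to give a hemiaminal alkoxide that releases the aldehyde only on work-up (Bouveault-type formylation).

Step 11
Reactants: 9 4β-[2,6-bis(benzyloxy)-4-hydroxyphenyl]-hepta-O-benzylepicatechin gallate; 16 8-formyl-penta-O-benzylcatechin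
Product: 18 ortho-hydroxybenzhydrol in which one carbon ortho to the phenol OH of 9 carries CH(OH)(penta-O-benzylcatechin-8-yl) (both carbinol epimers), via bromomagnesium phenoxide 17 (not isolated)
Conditions: EtMgBr (1.0 equiv), toluene, 0 °C; 16, rt; H2O, 0 °C
Reagents that add atoms: none
Why: ortho-Selective hydroxyalkylation of a magnesium phenoxide: the aldehyde is activated on magnesium and delivered to the carbon ortho to the phenoxide oxygen through a six-membered chelate in a non-coordinating solvent, the two ortho carbons are equivalent by symmetry, the single equivalent of Grignard base is consumed by the phenol before it can reach the ester, and the carbinol centre forms as both epimers and is erased in step 12.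

Step 12
Reactants: 18 ortho-hydroxybenzhydrol (both carbinol epimers); 19 (tert-butyldimethylsilyloxy)acetaldehyde
Product: 23 3,4-trans-3-(tert-butyldimethylsilyloxy)-4-(penta-O-benzylcatechin-8-yl)-5,7-bis(benzyloxy)-6-(hepta-O-benzylepicatechin-gallate-4β-yl)chroman-2-ol (anomeric mixture), via ortho-quinone methide 20 (not isolated), via silyloxy enamine 21 (not isolated), via open hydroxy aldehyde 22 (not isolated)
Conditions: 19 (3 equiv), (S)-α,α-diphenylprolinol trimethylsilyl ether (20 mol%), PhCO2H (20 mol%), CH2Cl2, 0 °C → rt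
Reagents that add atoms: none
Why: Benzoic acid dehydrates both epimers of 18 to the ortho-quinone methide 20, whose carbonyl oxygen is the future O1; the E-enamine 21 adds through the face remote from the diaryl(silyloxy)methyl group to the exocyclic carbon (C3–C4), ring A rearomatises, and hydrolysis releases the hydroxy aldehyde 22 and the catalyst. The phenol of 22 then adds to the aldehyde carbon (O1–C2) in a 6-exo-trig hemiacetalisation, which closes pyran ring C. The closest known reaction type is the diarylprolinol silyl ether-catalysed formal [4+2] annulation of aldehydes with ortho-quinone methides made in situ from ortho-hydroxybenzhydrols, which gives trans-3,4-disubstituted chroman-2-ols. C4 is set by the catalyst, since in the open synclinal transition state the catechin ring lies anti to the enamine C=C and the quinone methide ring carbon on the nitrogen side, so that one face of the methide carbon is presented; C3 is set by the enamine face and, being α to the aldehyde in 22, can also settle into the more stable 3,4-trans lactol, while C2 stays an anomeric mixture that step 15 removes. The step needs reagent control over the remote stereocentres of both flavan units and enamine addition faster than self-aldolisation of 19; regiochemistry is not at issue because 18 has one free phenol and its upper unit sits para to that hydroxyl.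

Step 13
Reactants: 23 chroman-2-ol (anomeric mixture)
Product: 24 the corresponding chroman-2-yl acetate (anomeric mixture)
Conditions: Ac2O, pyridine, DMAP (cat.), CH2Cl2, 0 °C → rt
Reagents that add atoms: acetic anhydride, CC(=O)OC(C)=O
Why: DMAP-catalysed acylation of the only free hydroxyl turns the lactol into an anomeric acetate, the leaving group for step 15, and both anomers serve.

Step 14
Reactants: 25 4-bromo-1,2-bis(benzyloxy)benzene
Product: 28 potassium [3,4-bis(benzyloxy)phenyl]trifluoroborate, via aryllithium 26 (not isolated), via lithium aryltriisopropoxyborate 27 (not isolated)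
Conditions: n-BuLi, THF, −78 °C; B(OiPr)3, −78 °C → rt; aq. KHF2, MeOH, rt
Reagents that add atoms: triisopropyl borate, CC(C)OB(OC(C)C)OC(C)C; potassium hydrogen difluoride, F.[F-].[K+]
Why: Bromine–lithium exchange, borylation of the aryllithium with the borate ester and exchange of the alkoxides for fluoride with KHF2, the standard preparation of a potassium aryltrifluoroborate.

Step 15
Reactants: 24 chroman-2-yl acetate; 28 potassium [3,4-bis(benzyloxy)phenyl]trifluoroborate
Product: 29 hexadeca-O-benzyl trimer with middle 3-O-TBS (middle ring 2,3-cis-3,4-trans)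
Conditions: 28 (2 equiv), BF3·OEt2 (3 equiv), CH2Cl2/MeCN, −40 → 0 °C; H2O
Reagents that add atoms: none
Why: BF3-mediated addition of an aryltrifluoroborate to an acetal-derived oxocarbenium ion (C-arylation of an anomeric acetate): BF3 ionises the acetate and unmasks the aryldifluoroborane, whose ipso carbon delivers the aryl group from the borate counter-ion faster than the benzylated phloroglucinol rings can attack, and the aryl group enters on the face anti to the C4 catechin ring through the half-chair with the 3-silyloxy group pseudoequatorial (2-alkoxy oxocarbenium ions generally give 1,2-cis products), which sets C2 cis to O3 and trans to the C4 aryl.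

Step 16
Reactants: 29 middle-unit 3-O-TBS trimer
Product: 30 hexadeca-O-benzyl trimer (free middle 3-OH)
Conditions: TBAF, AcOH, THF, rt → 45 °C
Reagents that add atoms: none
Why: Fluoride desilylation of the hindered secondary silyl ether under acetic acid buffering, which spares the upper gallate ester and all benzyl ethers and leaves C3 unchanged.

Step 17
Reactants: 30 middle 3-OH trimer; 3 3,4,5-tris(benzyloxy)benzoic acid
Product: 31 nonadeca-O-benzyl derivative of the target
Conditions: 3 (3 equiv), DCC, DMAP, CH2Cl2, rt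
Reagents that add atoms: none
Why: Steglich esterification: the carbodiimide-activated acid is transferred by DMAP to the hindered axial C3 hydroxyl, the only free hydroxyl, with retention at C3.

Step 18
Reactants: 31 nonadeca-O-benzyl trimer digallate
Product: 32 CNP0112921.1
Conditions: H2 (1 atm), Pd(OH)2/C, THF/MeOH/H2O, rt
Reagents that add atoms: none
Why: Catalytic hydrogenolysis cleaves all nineteen benzyl ethers (aryl and the one alkyl) as toluene under neutral conditions that leave the two gallate esters, the interflavan bonds and all eight stereocentres intact.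

Compound list

1 | (−)-epicatechin (2R,3R) | O[C@@H]1Cc2c(O)cc(O)cc2O[C@@H]1c1ccc(O)c(O)c1 | starting material
2 | 5,7,3',4'-tetra-O-benzyl-(−)-epicatechin | O[C@@H]1Cc2c(OCc9ccccc9)cc(OCc9ccccc9)cc2O[C@@H]1c8ccc(OCc9ccccc9)c(OCc9ccccc9)c8 | intermediate
3 | 3,4,5-tris(benzyloxy)benzoic acid | OC(=O)c1cc(OCc2ccccc2)c(OCc2ccccc2)c(OCc2ccccc2)c1 | starting material
4 | hepta-O-benzyl-(−)-epicatechin gallate | O=C(c7cc(OCc9ccccc9)c(OCc9ccccc9)c(OCc9ccccc9)c7)O[C@@H]1Cc2c(OCc9ccccc9)cc(OCc9ccccc9)cc2O[C@@H]1c8ccc(OCc9ccccc9)c(OCc9ccccc9)c8 | intermediate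
5 | 4β-(2-ethoxyethoxy)-hepta-O-benzylepicatechin gallate (3,4-trans) | O=C(c7cc(OCc9ccccc9)c(OCc9ccccc9)c(OCc9ccccc9)c7)O[C@@H]1[C@@H](OCCOCC)c2c(OCc9ccccc9)cc(OCc9ccccc9)cc2O[C@@H]1c8ccc(OCc9ccccc9)c(OCc9ccccc9)c8 | intermediate
6 | 3,5-bis(benzyloxy)phenol | Oc1cc(OCc2ccccc2)cc(OCc2ccccc2)c1 | starting material
7 | [3,5-bis(benzyloxy)phenoxy]triisopropylsilane | CC(C)[Si](Oc1cc(OCc2ccccc2)cc(OCc2ccccc2)c1)(C(C)C)C(C)C | intermediate
8 | 4β-[2,6-bis(benzyloxy)-4-(triisopropylsilyloxy)phenyl]-hepta-O-benzylepicatechin gallate | O=C(c7cc(OCc9ccccc9)c(OCc9ccccc9)c(OCc9ccccc9)c7)O[C@@H]1[C@@H](c3c(OCc9ccccc9)cc(O[Si](C(C)C)(C(C)C)C(C)C)cc3OCc9ccccc9)c2c(OCc9ccccc9)cc(OCc9ccccc9)cc2O[C@@H]1c8ccc(OCc9ccccc9)c(OCc9ccccc9)c8 | intermediate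
9 | 4β-[2,6-bis(benzyloxy)-4-hydroxyphenyl]-hepta-O-benzylepicatechin gallate | O=C(c7cc(OCc9ccccc9)c(OCc9ccccc9)c(OCc9ccccc9)c7)O[C@@H]1[C@@H](c3c(OCc9ccccc9)cc(O)cc3OCc9ccccc9)c2c(OCc9ccccc9)cc(OCc9ccccc9)cc2O[C@@H]1c8ccc(OCc9ccccc9)c(OCc9ccccc9)c8 | intermediate
10 | (+)-catechin (2R,3S) | O[C@H]1Cc2c(O)cc(O)cc2O[C@@H]1c1ccc(O)c(O)c1 | starting material
11 | 5,7,3',4'-tetra-O-benzyl-(+)-catechin | c1c(OCc9ccccc9)cc(OCc9ccccc9)c2c1O[C@H](c8ccc(OCc9ccccc9)c(OCc9ccccc9)c8)[C@@H](O)C2 | intermediate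
12 | 3,5,7,3',4'-penta-O-benzyl-(+)-catechin | c1c(OCc9ccccc9)cc(OCc9ccccc9)c2c1O[C@H](c8ccc(OCc9ccccc9)c(OCc9ccccc9)c8)[C@@H](OCc9ccccc9)C2 | intermediate
13 | 8-bromo-penta-O-benzylcatechin | Brc1c(OCc9ccccc9)cc(OCc9ccccc9)c2c1O[C@H](c8ccc(OCc9ccccc9)c(OCc9ccccc9)c8)[C@@H](OCc9ccccc9)C2 | intermediate
14 | 8-lithio-penta-O-benzylcatechin | [Li]c1c(OCc9ccccc9)cc(OCc9ccccc9)c2c1O[C@H](c8ccc(OCc9ccccc9)c(OCc9ccccc9)c8)[C@@H](OCc9ccccc9)C2 | intermediate (not isolated)
15 | lithium hemiaminal alkoxide from 14 and DMF | [Li]OC(N(C)C)c1c(OCc9ccccc9)cc(OCc9ccccc9)c2c1O[C@H](c8ccc(OCc9ccccc9)c(OCc9ccccc9)c8)[C@@H](OCc9ccccc9)C2 | intermediate (not isolated)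
16 | 8-formyl-penta-O-benzylcatechin | O=Cc1c(OCc9ccccc9)cc(OCc9ccccc9)c2c1O[C@H](c8ccc(OCc9ccccc9)c(OCc9ccccc9)c8)[C@@H](OCc9ccccc9)C2 | intermediate
17 | bromomagnesium phenoxide of 9 | O=C(c7cc(OCc9ccccc9)c(OCc9ccccc9)c(OCc9ccccc9)c7)O[C@@H]1[C@@H](c3c(OCc9ccccc9)cc(O[Mg]Br)cc3OCc9ccccc9)c2c(OCc9ccccc9)cc(OCc9ccccc9)cc2O[C@@H]1c8ccc(OCc9ccccc9)c(OCc9ccccc9)c8 | intermediate (not isolated)
18 | ortho-hydroxybenzhydrol (both carbinol epimers) | O=C(c7cc(OCc9ccccc9)c(OCc9ccccc9)c(OCc9ccccc9)c7)O[C@@H]1[C@@H](c3c(OCc9ccccc9)cc(O)c(C(O)c5c(OCc9ccccc9)cc(OCc9ccccc9)c6c5O[C@H](c8ccc(OCc9ccccc9)c(OCc9ccccc9)c8)[C@@H](OCc9ccccc9)C6)c3OCc9ccccc9)c2c(OCc9ccccc9)cc(OCc9ccccc9)cc2O[C@@H]1c8ccc(OCc9ccccc9)c(OCc9ccccc9)c8 | intermediate (key-step precursor)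
19 | (tert-butyldimethylsilyloxy)acetaldehyde | CC(C)(C)[Si](C)(C)OCC=O | starting material
20 | ortho-quinone methide from 18 (exocyclic geometry not fixed) | O=C(c7cc(OCc9ccccc9)c(OCc9ccccc9)c(OCc9ccccc9)c7)O[C@@H]1[C@@H](C3=C(OCc9ccccc9)C(=Cc5c(OCc9ccccc9)cc(OCc9ccccc9)c6c5O[C@H](c8ccc(OCc9ccccc9)c(OCc9ccccc9)c8)[C@@H](OCc9ccccc9)C6)C(=O)C=C3OCc9ccccc9)c2c(OCc9ccccc9)cc(OCc9ccccc9)cc2O[C@@H]1c8ccc(OCc9ccccc9)c(OCc9ccccc9)c8 | intermediate (not isolated)
21 | (E)-enamine of 19 with (S)-α,α-diphenylprolinol trimethylsilyl ether | CC(C)(C)[Si](C)(C)O/C=C/N1CCC[C@H]1C(c1ccccc1)(c1ccccc1)O[Si](C)(C)C | intermediate (not isolated)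
22 | open hydroxy aldehyde (2-silyloxy-3,3-diarylpropanal with free phenol) | O=C(c7cc(OCc9ccccc9)c(OCc9ccccc9)c(OCc9ccccc9)c7)O[C@@H]1[C@@H](c3c(OCc9ccccc9)cc(O)c(c3OCc9ccccc9)[C@H](c5c(OCc9ccccc9)cc(OCc9ccccc9)c6c5O[C@H](c8ccc(OCc9ccccc9)c(OCc9ccccc9)c8)[C@@H](OCc9ccccc9)C6)[C@@H](O[Si](C)(C)C(C)(C)C)C=O)c2c(OCc9ccccc9)cc(OCc9ccccc9)cc2O[C@@H]1c8ccc(OCc9ccccc9)c(OCc9ccccc9)c8 | intermediate (not isolated)
23 | 3,4-trans 3-silyloxy-4-(catechin-8-yl)chroman-2-ol with the upper unit at C6 (anomeric mixture) | O=C(c7cc(OCc9ccccc9)c(OCc9ccccc9)c(OCc9ccccc9)c7)O[C@@H]1[C@@H](c3c(OCc9ccccc9)cc4c(c3OCc9ccccc9)[C@H](c5c(OCc9ccccc9)cc(OCc9ccccc9)c6c5O[C@H](c8ccc(OCc9ccccc9)c(OCc9ccccc9)c8)[C@@H](OCc9ccccc9)C6)[C@@H](O[Si](C)(C)C(C)(C)C)C(O)O4)c2c(OCc9ccccc9)cc(OCc9ccccc9)cc2O[C@@H]1c8ccc(OCc9ccccc9)c(OCc9ccccc9)c8 | intermediate (key-step product)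
24 | chroman-2-yl acetate of 23 (anomeric mixture) | O=C(c7cc(OCc9ccccc9)c(OCc9ccccc9)c(OCc9ccccc9)c7)O[C@@H]1[C@@H](c3c(OCc9ccccc9)cc4c(c3OCc9ccccc9)[C@H](c5c(OCc9ccccc9)cc(OCc9ccccc9)c6c5O[C@H](c8ccc(OCc9ccccc9)c(OCc9ccccc9)c8)[C@@H](OCc9ccccc9)C6)[C@@H](O[Si](C)(C)C(C)(C)C)C(OC(C)=O)O4)c2c(OCc9ccccc9)cc(OCc9ccccc9)cc2O[C@@H]1c8ccc(OCc9ccccc9)c(OCc9ccccc9)c8 | intermediate
25 | 4-bromo-1,2-bis(benzyloxy)benzene | Brc1ccc(OCc2ccccc2)c(OCc2ccccc2)c1 | starting material
26 | 3,4-bis(benzyloxy)phenyllithium | [Li]c1ccc(OCc2ccccc2)c(OCc2ccccc2)c1 | intermediate (not isolated)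
27 | lithium [3,4-bis(benzyloxy)phenyl]triisopropoxyborate | [Li+].CC(C)O[B-](OC(C)C)(OC(C)C)c1ccc(OCc2ccccc2)c(OCc2ccccc2)c1 | intermediate (not isolated)
28 | potassium [3,4-bis(benzyloxy)phenyl]trifluoroborate | [K+].F[B-](F)(F)c1ccc(OCc2ccccc2)c(OCc2ccccc2)c1 | intermediate
29 | hexadeca-O-benzyl trimer with middle 3-O-TBS (middle ring 2,3-cis-3,4-trans) | O=C(c7cc(OCc9ccccc9)c(OCc9ccccc9)c(OCc9ccccc9)c7)O[C@@H]1[C@@H](c3c(OCc9ccccc9)cc4c(c3OCc9ccccc9)[C@H](c5c(OCc9ccccc9)cc(OCc9ccccc9)c6c5O[C@H](c8ccc(OCc9ccccc9)c(OCc9ccccc9)c8)[C@@H](OCc9ccccc9)C6)[C@@H](O[Si](C)(C)C(C)(C)C)[C@@H](c8ccc(OCc9ccccc9)c(OCc9ccccc9)c8)O4)c2c(OCc9ccccc9)cc(OCc9ccccc9)cc2O[C@@H]1c8ccc(OCc9ccccc9)c(OCc9ccccc9)c8 | intermediate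
30 | hexadeca-O-benzyl trimer with free middle 3-OH | O=C(c7cc(OCc9ccccc9)c(OCc9ccccc9)c(OCc9ccccc9)c7)O[C@@H]1[C@@H](c3c(OCc9ccccc9)cc4c(c3OCc9ccccc9)[C@H](c5c(OCc9ccccc9)cc(OCc9ccccc9)c6c5O[C@H](c8ccc(OCc9ccccc9)c(OCc9ccccc9)c8)[C@@H](OCc9ccccc9)C6)[C@@H](O)[C@@H](c8ccc(OCc9ccccc9)c(OCc9ccccc9)c8)O4)c2c(OCc9ccccc9)cc(OCc9ccccc9)cc2O[C@@H]1c8ccc(OCc9ccccc9)c(OCc9ccccc9)c8 | intermediate
31 | nonadeca-O-benzyl trimer digallate | O=C(c7cc(OCc9ccccc9)c(OCc9ccccc9)c(OCc9ccccc9)c7)O[C@@H]1[C@@H](c3c(OCc9ccccc9)cc4c(c3OCc9ccccc9)[C@H](c5c(OCc9ccccc9)cc(OCc9ccccc9)c6c5O[C@H](c8ccc(OCc9ccccc9)c(OCc9ccccc9)c8)[C@@H](OCc9ccccc9)C6)[C@@H](OC(=O)c7cc(OCc9ccccc9)c(OCc9ccccc9)c(OCc9ccccc9)c7)[C@@H](c8ccc(OCc9ccccc9)c(OCc9ccccc9)c8)O4)c2c(OCc9ccccc9)cc(OCc9ccccc9)cc2O[C@@H]1c8ccc(OCc9ccccc9)c(OCc9ccccc9)c8 | intermediate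
32 | target | O=C(O[C@@H]1[C@@H](c2c(O)cc3c(c2O)[C@H](c2c(O)cc(O)c4c2O[C@H](c2ccc(O)c(O)c2)[C@@H](O)C4)[C@@H](OC(=O)c2cc(O)c(O)c(O)c2)[C@@H](c2ccc(O)c(O)c2)O3)c2c(O)cc(O)cc2O[C@@H]1c1ccc(O)c(O)c1)c1cc(O)c(O)c(O)c1 | target

Total step count: 18. Longest linear sequence: 12 steps (1, 2, 3, 5, 6, 11, 12, 13, 15, 16, 17, 18; the catechin branch, steps 7–10, joins at step 11).

Steps most likely to fail

Step 12. The quinone methide is electron-rich and flanked on both sides, so enamine addition may be slow; the quinone methide could then dimerise, be trapped by a neighbouring arene or revert, and the catalyst may not override the bias of the two flavan units at C4. The fallback sets out from benzhydrol 18 and aldehyde 19 and returns at lactol 23. Aldehyde 19 is converted with TBSOTf and Et3N into the enediol bis-silyl ether (Z)-1,2-bis(tert-butyldimethylsilyloxy)ethene F1. A chiral BINOL-derived phosphoric acid then generates the quinone methide from 18 and catalyses its inverse-electron-demand hetero-Diels–Alder reaction with F1, forming C3–C4 and O1–C2 in the 2,3-cis-2,3-bis(silyloxy)chroman F2. Selective hydrolysis of the anomeric silyl acetal (AcOH, THF/H2O) gives 23, in which C3 can still be equilibrated to the trans lactol with a mild amine base.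

Step 15. Aryl transfer may be slower than loss of the C3 proton from the oxocarbenium ion or its capture by a benzylated phloroglucinol ring of a second molecule, and the aryl group may enter on the face cis to the C4 aryl. The fallback sets out from lactol 23 and bromide 25 and returns at 29; it sets C2 in an open-chain addition and closes the ring afterwards. Bromide 25 and magnesium give the Grignard reagent 3,4-bis(benzyloxy)phenylmagnesium bromide F3. F3 is added in excess at −78 → −40 °C; the first equivalent is spent on the lactol hydroxyl and opens the ring to the phenoxide aldehyde. Non-chelation addition anti to the silyloxy group is expected, and the hindered gallate should survive at this temperature. The product is the 1,2-anti phenol carbinol F4. An intramolecular Mitsunobu reaction (PPh3, DIAD, THF) then forms O1–C2 with inversion and gives the 2,3-cis flavan 29.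

Step 11. The aldehyde is hindered and deactivated by three ring oxygens, so C–C bond formation may stall, and the magnesium salt of the very electron-rich benzhydrol may ionise to the quinone methide and pick up a second phenoxide. The fallback sets out from phenol 9 and bromide 13 and returns at benzhydrol 18, with the polarity reversed. Ortho-formylation of 9 (MgCl2, Et3N, paraformaldehyde, MeCN; the two ortho carbons are equivalent) gives the salicylaldehyde 4β-[2,6-bis(benzyloxy)-3-formyl-4-hydroxyphenyl]-hepta-O-benzylepicatechin gallate F5. The aryllithium 14, made from 13 as in step 10 and used in twofold amount at −78 °C (the first equivalent is spent on the phenol), then adds to the aldehyde of F5 to give 18.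

Further compounds

F1 | step 12 | (Z)-1,2-bis(tert-butyldimethylsilyloxy)ethene | CC(C)(C)[Si](C)(C)O/C=C\O[Si](C)(C)C(C)(C)C
F2 | step 12 | 2,3-cis-3,4-trans 2,3-bis(tert-butyldimethylsilyloxy)chroman cycloadduct | O=C(c7cc(OCc9ccccc9)c(OCc9ccccc9)c(OCc9ccccc9)c7)O[C@@H]1[C@@H](c3c(OCc9ccccc9)cc4c(c3OCc9ccccc9)[C@H](c5c(OCc9ccccc9)cc(OCc9ccccc9)c6c5O[C@H](c8ccc(OCc9ccccc9)c(OCc9ccccc9)c8)[C@@H](OCc9ccccc9)C6)[C@@H](O[Si](C)(C)C(C)(C)C)[C@@H](O[Si](C)(C)C(C)(C)C)O4)c2c(OCc9ccccc9)cc(OCc9ccccc9)cc2O[C@@H]1c8ccc(OCc9ccccc9)c(OCc9ccccc9)c8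
F3 | step 15 | 3,4-bis(benzyloxy)phenylmagnesium bromide | Br[Mg]c1ccc(OCc2ccccc2)c(OCc2ccccc2)c1
F4 | step 15 | 1,2-anti phenol carbinol (1-aryl-2-silyloxy-3,3-diarylpropan-1-ol with free phenol) | O=C(c7cc(OCc9ccccc9)c(OCc9ccccc9)c(OCc9ccccc9)c7)O[C@@H]1[C@@H](c3c(OCc9ccccc9)cc(O)c(c3OCc9ccccc9)[C@H](c5c(OCc9ccccc9)cc(OCc9ccccc9)c6c5O[C@H](c8ccc(OCc9ccccc9)c(OCc9ccccc9)c8)[C@@H](OCc9ccccc9)C6)[C@@H](O[Si](C)(C)C(C)(C)C)[C@H](c8ccc(OCc9ccccc9)c(OCc9ccccc9)c8)O)c2c(OCc9ccccc9)cc(OCc9ccccc9)cc2O[C@@H]1c8ccc(OCc9ccccc9)c(OCc9ccccc9)c8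
F5 | step 11 | 4β-[2,6-bis(benzyloxy)-3-formyl-4-hydroxyphenyl]-hepta-O-benzylepicatechin gallate | O=C(c7cc(OCc9ccccc9)c(OCc9ccccc9)c(OCc9ccccc9)c7)O[C@@H]1[C@@H](c3c(OCc9ccccc9)cc(O)c(C=O)c3OCc9ccccc9)c2c(OCc9ccccc9)cc(OCc9ccccc9)cc2O[C@@H]1c8ccc(OCc9ccccc9)c(OCc9ccccc9)c8
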